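## Retrosynthetic overview

1. The strategy rests on C5 of the 1,2-dioxolane ring (O1–O2–C3–C4–C5). C5 carries a methyl group and the C16 chain, and the C1′–C2′ bond of that chain can be written as a transposed E-alkene. O1–C5 is therefore an allylic (SN2′) substitution whose stereochemical information is stored at a C2′ carbinol.
2. Endgame disconnections: C9′=C10′ (HWE of a C9′ aldehyde with a heptadienyl phosphonate), CO2H (oxidation of the hydroxyethyl arm), and saturated C1′–C2′ (diimide reduction of the transposed alkene).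
3. Key disconnection: O1–C5, closed from a C3 tertiary hydroperoxide, an E-C5=C1′ alkene and a (R)-C2′ allylic alcohol. The arm hydroxyl is masked so that OOH is the only nucleophile.
4. C3–OOH comes from invertive perhydrolysis of a 2,2-disubstituted oxetane made from (R)-mevalonolactone. C1′–C2′ comes from a vinyllithium and a Weinreb amide, followed by CBS reduction. The E-alkene is fixed by syn-carboalumination, because ketone olefination would pass through a β-oxetanyl ketone that is open to E1cB opening and gives E/Z mixtures.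
5. Ring order: the temporary oxetane is formed in step 3 and opened in step 9. The 1,2-dioxolane, the only ring of the target, is formed in step 12.

Key step: step 12

Numbering used in the text: dioxolane O1, O2, C3, C4, C5; acetic arm C1 (CO2H) and C2; chain C1′–C16′. TBS = tert-butyldimethylsilyl, TBDPS = tert-butyldiphenylsilyl.

Assumption: the closure is taken to be net syn-SN2′, meaning O1 enters C5 on the face from which the C2′ hydroxyl leaves, as in Pd(II) cyclisations of hydroxy allylic alcohols. If it proved net anti, (R)-Me-CBS in step 7 would supply the C2′ epimer and nothing else would change.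

## Route

Step 1
Reactants: 1 (R)-mevalonolactone
Product: 3 (3S)-3-methylhex-5-yne-1,3-diol, via (4R)-4-methyloxane-2,4-diol 2 (not isolated)
Conditions: DIBAL-H (2.2 equiv), CH2Cl2, −78 °C; then MeOH, K2CO3, Ohira–Bestmann reagent, −78 °C → rt; Rochelle salt work-up
Reagents that add atoms: dimethyl (1-diazo-2-oxopropyl)phosphonate, CC(=O)C(=[N+]=[N-])P(=O)(OC)OC
Why: DIBAL-H stops at the aluminium lactolate at −78 °C and, after the methanol quench, the open hydroxy-aldehyde fraction of lactol 2 is intercepted by the diazophosphonate anion (one-pot ester-to-alkyne reduction/Ohira–Bestmann variant of the Seyferth–Gilbert homologation, known for β-hydroxy lactols); the tertiary carbinol is untouched and its descriptor changes from R to S only through the ligand ranking.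

Step 2
Reactants: 3 (3S)-3-methylhex-5-yne-1,3-diol
Product: 5 (3S,5E)-6-iodo-3,5-dimethylhex-5-ene-1,3-diol, via the (E)-alkenyldimethylalane bis(dimethylaluminium alkoxide) 4 (not isolated)
Conditions: AlMe3 (5 equiv), Cp2ZrCl2 (0.3 equiv), CH2Cl2, 0 °C → rt; then I2, THF, −30 → 0 °C
Reagents that add atoms: trimethylaluminium, C[Al](C)C; iodine, II
Why: Zr-catalysed Negishi carboalumination, run on the bis(aluminium alkoxide) as for free homopropargylic alcohols, adds CH3 to the inner and Al to the terminal alkyne carbon in a syn fashion, and iodinolysis with retention should give only the E-iodoalkene that fixes the later C5=C1′ geometry.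

Step 3
Reactants: 5 (3S,5E)-6-iodo-3,5-dimethylhex-5-ene-1,3-diol
Product: 7 (2S)-2-[(2E)-3-iodo-2-methylprop-2-en-1-yl]-2-methyloxetane, via (3S,5E)-3-hydroxy-6-iodo-3,5-dimethylhex-5-en-1-yl 4-methylbenzenesulfonate 6 (not isolated)
Conditions: KOtBu (1.05 equiv), THF, 0 °C; TsCl (1.0 equiv); then KOtBu (1.2 equiv), 0 °C → rt
Reagents that add atoms: none
Why: The primary alkoxide is sulfonylated selectively and the tertiary alkoxide then displaces the tosylate in a 4-exo-tet Williamson closure (one-pot oxetane synthesis from a 1,3-diol), so the C3–O bond is never broken and the configuration is retained, while KOtBu spares the vinyl iodide.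

Step 4
Reactants: 8 8-hydroxyoctanoic acid
Product: 9 8-hydroxy-N-methoxy-N-methyloctanamide
Conditions: MeNHOMe·HCl, EDC·HCl, HOBt (cat.), Et3N, CH2Cl2, 0 °C → rt
Reagents that add atoms: N,O-dimethylhydroxylamine hydrochloride, CNOC.Cl
Why: In this carbodiimide amide coupling the amine outcompetes the remote primary hydroxyl for the activated ester.

Step 5
Reactants: 9 8-hydroxy-N-methoxy-N-methyloctanamide
Product: 10 8-[(tert-butyldiphenylsilyl)oxy]-N-methoxy-N-methyloctanamide
Conditions: TBDPSCl, imidazole, DMF, rt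
Reagents that add atoms: tert-butyl(chloro)diphenylsilane, CC(C)(C)[Si](Cl)(c1ccccc1)c1ccccc1
Why: This is a standard imidazole-promoted silylation, and TBDPS is chosen because the C9′ ether must survive TMSOTf/H2O2 (step 9) and Pd(II) (step 12) and must remain when a primary TBS ether is removed (step 14).

Step 6
Reactants: 7 (2S)-2-[(2E)-3-iodo-2-methylprop-2-en-1-yl]-2-methyloxetane; 10 8-[(tert-butyldiphenylsilyl)oxy]-N-methoxy-N-methyloctanamide
Product: 12 (2E)-11-[(tert-butyldiphenylsilyl)oxy]-2-methyl-1-[(2S)-2-methyloxetan-2-yl]undec-2-en-4-one, via (E)-2-methyl-3-[(2S)-2-methyloxetan-2-yl]prop-1-en-1-yllithium 11 (not isolated)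
Conditions: t-BuLi (2.05 equiv), Et2O, −78 °C; then 10, −78 → 0 °C; aq NH4Cl
Reagents that add atoms: none
Why: Iodine–lithium exchange proceeds with retention of alkene geometry and the Weinreb ketone synthesis stops at the chelated tetrahedral adduct, forming C1′–C2′ without over-addition, while an oxetane without Lewis acid activation is inert to organolithiums at −78 °C.

Step 7
Reactants: 12 (2E)-11-[(tert-butyldiphenylsilyl)oxy]-2-methyl-1-[(2S)-2-methyloxetan-2-yl]undec-2-en-4-one
Product: 13 (2E,4R)-11-[(tert-butyldiphenylsilyl)oxy]-2-methyl-1-[(2S)-2-methyloxetan-2-yl]undec-2-en-4-ol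
Conditions: (S)-Me-CBS (0.3 equiv), catecholborane (2 equiv), toluene, −78 °C
Reagents that add atoms: none
Why: In the Corey–Bakshi–Shibata reduction the β,β-disubstituted alkenyl arm acts as the large group and the n-alkyl arm as the small one, so the (S)-oxazaborolidine should deliver hydride 1,2 to the face that gives the R carbinol at C2′, in the same sense as acetophenone giving (R)-1-phenylethanol.

Step 8
Reactants: 13 (2E,4R)-11-[(tert-butyldiphenylsilyl)oxy]-2-methyl-1-[(2S)-2-methyloxetan-2-yl]undec-2-en-4-ol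
Product: 14 (2E,4R)-11-[(tert-butyldiphenylsilyl)oxy]-2-methyl-1-[(2S)-2-methyloxetan-2-yl]undec-2-en-4-yl acetate
Conditions: Ac2O, pyridine, DMAP (cat.), CH2Cl2, 0 °C → rt
Reagents that add atoms: acetic anhydride, CC(=O)OC(C)=O
Why: DMAP-catalysed acetylation masks the C2′ hydroxyl, because a free allylic alcohol flanked by a trisubstituted alkene would ionise under the acidic perhydrolysis of step 9 whereas the ester ionises far more slowly than the strained oxetane opens.

Step 9
Reactants: 14 (2E,4R)-11-[(tert-butyldiphenylsilyl)oxy]-2-methyl-1-[(2S)-2-methyloxetan-2-yl]undec-2-en-4-yl acetate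
Product: 15 (3R,5E,7R)-14-[(tert-butyldiphenylsilyl)oxy]-3-hydroperoxy-1-hydroxy-3,5-dimethyltetradec-5-en-7-yl acetate
Conditions: anhydrous H2O2 in Et2O (10 equiv), TMSOTf (0.3 equiv), Et2O, −78 → −20 °C; aq NaHCO3
Reagents that add atoms: hydrogen peroxide, OO
Why: In the Lewis-acid-mediated perhydrolysis of a 2,2-disubstituted oxetane, H2O2 attacks the activated tertiary C3–O carbon from the rear in a strain-releasing SN2-like opening, so C3 is inverted (2S oxetane to 3R hydroperoxide, the configuration of the target) and the primary alcohol of the arm is released.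

Step 10
Reactants: 15 (3R,5E,7R)-14-[(tert-butyldiphenylsilyl)oxy]-3-hydroperoxy-1-hydroxy-3,5-dimethyltetradec-5-en-7-yl acetate
Product: 16 (3R,5E,7R)-1-[(tert-butyldimethylsilyl)oxy]-3-[(tert-butyldimethylsilyl)peroxy]-14-[(tert-butyldiphenylsilyl)oxy]-3,5-dimethyltetradec-5-en-7-yl acetate
Conditions: TBSCl (2.5 equiv), imidazole (5 equiv), DMF, 0 °C → rt
Reagents that add atoms: tert-butyl(chloro)dimethylsilane, CC(C)(C)[Si](C)(C)Cl
Why: Imidazole-promoted silylation takes both the primary alcohol and the more acidic hydroperoxide (tert-alkyl silyl peroxides are stable, isolable compounds), which is more dependable than a selective protection of OH beside OOH.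

Step 11
Reactants: 16 (3R,5E,7R)-1-[(tert-butyldimethylsilyl)oxy]-3-[(tert-butyldimethylsilyl)peroxy]-14-[(tert-butyldiphenylsilyl)oxy]-3,5-dimethyltetradec-5-en-7-yl acetate
Product: 17 (3R,5E,7R)-1-[(tert-butyldimethylsilyl)oxy]-14-[(tert-butyldiphenylsilyl)oxy]-3-hydroperoxy-3,5-dimethyltetradec-5-en-7-ol
Conditions: K2CO3, MeOH, 0 °C → rt
Reagents that add atoms: none
Why: Base-catalysed methanolysis removes the acetate and also the silyl group on the peroxide, whose anion is a much better leaving group from silicon than an alkoxide, while the alkyl TBS and TBDPS ethers stay and the tertiary hydroperoxide has no α-hydrogen for a Kornblum–DeLaMare fragmentation.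

Step 12
Reactants: 17 (3R,5E,7R)-1-[(tert-butyldimethylsilyl)oxy]-14-[(tert-butyldiphenylsilyl)oxy]-3-hydroperoxy-3,5-dimethyltetradec-5-en-7-ol
Product: 18 (3S,5S)-3-{2-[(tert-butyldimethylsilyl)oxy]ethyl}-5-{(1E)-9-[(tert-butyldiphenylsilyl)oxy]non-1-en-1-yl}-3,5-dimethyl-1,2-dioxolane
Conditions: PdCl2(MeCN)2 (10 mol %), THF, 0 °C
Reagents that add atoms: none
Why: Proposed new method: PdCl2(MeCN)2 should bind the C5=C1′ alkene on the face of the C2′ hydroxyl, the C3 hydroperoxide then adds to C5 to give a C1′–Pd σ-complex, and β-hydroxide elimination of PdCl(OH) releases the E-C1′=C2′ alkene while the HCl formed in the addition turns PdCl(OH) back into PdCl2 and water. The closest known reaction types are the Pd(II)-catalysed oxypalladation–β-hydroxide elimination of hydroxy allylic alcohols to 2-alkenyl tetrahydrofurans and tetrahydropyrans with 1,3-chirality transfer, the Pd(II)-catalysed cyclisation of unsaturated tertiary hydroperoxides to 1,2-dioxanes, and intramolecular peroxymercuration; a hydroperoxide has not been shown as the nucleophile of the transposing variant. The 1,2-dioxolane is closed 5-exo-trig by formation of O1–C5. The new quaternary centre C5 is controlled by the R carbinol at C2′: A1,3 strain with the C5 methyl group, which is cis to C2′, holds the C2′–H bond in the alkene plane so that the hydroxyl marks one alkene face, and net syn-SN2′ displacement on that face gives 5S in 18 (5R in the target after saturation) together with the E-alkene, whereas C3 is a spectator because the short tether reaches both faces. Chemoselectivity for OOH is secured by the TBS ether on the arm hydroxyl, which would otherwise close a tetrahydropyran 6-exo at the same carbon, and regioselectivity for C5 over C1′ (6-endo) is secured by the Markovnikov bias of the trisubstituted alkene and by the fact that only Pd at C1′ has a β-hydroxyl to expel. β-Hydride loss and ketone-forming O–O cleavage of the peroxypalladation adduct should be disfavoured because C5 carries no hydrogen and chloride-ligated Pd(II) expels a β-hydroxyl faster than the C2′ hydride.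

Step 13
Reactants: 18 (3S,5S)-3-{2-[(tert-butyldimethylsilyl)oxy]ethyl}-5-{(1E)-9-[(tert-butyldiphenylsilyl)oxy]non-1-en-1-yl}-3,5-dimethyl-1,2-dioxolane
Product: 19 (3S,5R)-3-{2-[(tert-butyldimethylsilyl)oxy]ethyl}-5-{9-[(tert-butyldiphenylsilyl)oxy]nonyl}-3,5-dimethyl-1,2-dioxolane
Conditions: 2-nitrobenzenesulfonohydrazide (excess, in portions), Et3N, CH2Cl2, rt
Reagents that add atoms: none
Why: Diimide reduction transfers H2 to the 1,2-disubstituted alkene in a concerted syn fashion and leaves the O–O bond alone, unlike catalytic hydrogenation, and no stereocentre is touched (the C5 descriptor changes only through the ligand ranking).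

Step 14
Reactants: 19 (3S,5R)-3-{2-[(tert-butyldimethylsilyl)oxy]ethyl}-5-{9-[(tert-butyldiphenylsilyl)oxy]nonyl}-3,5-dimethyl-1,2-dioxolane
Product: 20 2-[(3S,5R)-5-{9-[(tert-butyldiphenylsilyl)oxy]nonyl}-3,5-dimethyl-1,2-dioxolan-3-yl]ethanol
Conditions: PPTS (0.2 equiv), MeOH, rt
Reagents that add atoms: none
Why: Mild acid-catalysed methanolysis cleaves a primary TBS ether much faster than a primary TBDPS ether, and the tetrasubstituted dialkyl peroxide is stable to weak acid.

Step 15
Reactants: 20 2-[(3S,5R)-5-{9-[(tert-butyldiphenylsilyl)oxy]nonyl}-3,5-dimethyl-1,2-dioxolan-3-yl]ethanol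
Product: 21 2-[(3R,5R)-5-{9-[(tert-butyldiphenylsilyl)oxy]nonyl}-3,5-dimethyl-1,2-dioxolan-3-yl]acetic acid
Conditions: TEMPO (0.2 equiv), PhI(OAc)2 (2.5 equiv), MeCN/H2O 1:1, rt
Reagents that add atoms: water, O
Why: The oxoammonium (TEMPO/PhI(OAc)2) oxidation runs through the aldehyde hydrate to the acid in a weakly acidic medium, which avoids base-induced β-elimination of the peroxide from the β-peroxy aldehyde.

Step 16
Reactants: 21 2-[(3R,5R)-5-{9-[(tert-butyldiphenylsilyl)oxy]nonyl}-3,5-dimethyl-1,2-dioxolan-3-yl]acetic acid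
Product: 22 2-[(3R,5R)-5-(9-hydroxynonyl)-3,5-dimethyl-1,2-dioxolan-3-yl]acetic acid
Conditions: TBAF (3 equiv), AcOH (2 equiv), THF, rt
Reagents that add atoms: none
Why: Fluoride desilylation buffered with acetic acid removes the TBDPS group, and the dioxolane has no hydrogen on its peroxide carbons while the carboxylate resists α-deprotonation.

Step 17
Reactants: 22 2-[(3R,5R)-5-(9-hydroxynonyl)-3,5-dimethyl-1,2-dioxolan-3-yl]acetic acid
Product: 23 2-[(3R,5R)-3,5-dimethyl-5-(9-oxononyl)-1,2-dioxolan-3-yl]acetic acid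
Conditions: Dess–Martin periodinane (1.3 equiv), CH2Cl2, 0 °C → rt
Reagents that add atoms: none
Why: Dess–Martin oxidation stops at the aldehyde under neutral to weakly acidic conditions and tolerates the free acid and the peroxide.

Step 18
Reactants: 24 (2E,4E)-hepta-2,4-dienal
Product: 25 (2E,4E)-hepta-2,4-dien-1-ol
Conditions: NaBH4, MeOH, 0 °C
Reagents that add atoms: none
Why: Borohydride reduces the dienal in the 1,2 sense without touching the E,E-diene.

Step 19
Reactants: 25 (2E,4E)-hepta-2,4-dien-1-ol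
Product: 26 (2E,4E)-1-bromohepta-2,4-diene
Conditions: PBr3 (0.4 equiv), Et2O, 0 °C
Reagents that add atoms: phosphorus tribromide, BrP(Br)Br
Why: SN2 bromination of the primary dienylic alcohol through its phosphite ester at low temperature should keep the diene geometry, and the bromide is used directly.

Step 20
Reactants: 26 (2E,4E)-1-bromohepta-2,4-diene
Product: 27 diethyl [(2E,4E)-hepta-2,4-dien-1-yl]phosphonate
Conditions: P(OEt)3 (neat), 120 °C
Reagents that add atoms: triethyl phosphite, CCOP(OCC)OCC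
Why: The Michaelis–Arbuzov reaction of a primary dienylic bromide proceeds at the unhindered α-carbon, as for sorbyl bromide.

Step 21
Reactants: 23 2-[(3R,5R)-3,5-dimethyl-5-(9-oxononyl)-1,2-dioxolan-3-yl]acetic acid; 27 diethyl [(2E,4E)-hepta-2,4-dien-1-yl]phosphonate
Product: 29 2-[(3R,5R)-5-[(9E,11E,13E)-hexadeca-9,11,13-trien-1-yl]-3,5-dimethyl-1,2-dioxolan-3-yl]acetic acid (target), via diethyl [(2E,4E)-1-lithiohepta-2,4-dien-1-yl]phosphonate 28 (not isolated)
Conditions: 27 (3.2 equiv), LiHMDS (3.0 equiv), THF, −78 °C; then 23, −78 °C → rt; aq citric acid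
Reagents that add atoms: none
Why: In this Horner–Wadsworth–Emmons olefination the first equivalent of the delocalised phosphonate anion only forms the lithium carboxylate, which shields C2 from deprotonation, the next one olefinates the unhindered C9′ aldehyde with the E preference of allylic phosphonates, and the O–O bond is flanked by two fully substituted carbons that shield it from the soft carbanion.

## Compound list

1 | (R)-mevalonolactone, (4R)-4-hydroxy-4-methyloxan-2-one | C[C@@]1(O)CCOC(=O)C1 | starting material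
2 | (4R)-4-methyloxane-2,4-diol (lactol, anomer mixture) | C[C@@]1(O)CCOC(O)C1 | intermediate
3 | (3S)-3-methylhex-5-yne-1,3-diol | C[C@@](CC#C)(O)CCO | intermediate
4 | (E)-alkenyldimethylalane bis(dimethylaluminium alkoxide) derived from 3 | C[C@@](C/C(C)=C/[Al](C)C)(O[Al](C)C)CCO[Al](C)C | intermediate
5 | (3S,5E)-6-iodo-3,5-dimethylhex-5-ene-1,3-diol | C[C@@](C/C(C)=C/I)(O)CCO | intermediate
6 | (3S,5E)-3-hydroxy-6-iodo-3,5-dimethylhex-5-en-1-yl 4-methylbenzenesulfonate | C[C@@](C/C(C)=C/I)(O)CCOS(=O)(=O)c1ccc(C)cc1 | intermediate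
7 | (2S)-2-[(2E)-3-iodo-2-methylprop-2-en-1-yl]-2-methyloxetane | C[C@@]1(C/C(C)=C/I)OCC1 | intermediate
8 | 8-hydroxyoctanoic acid | OCCCCCCCC(=O)O | starting material
9 | 8-hydroxy-N-methoxy-N-methyloctanamide | OCCCCCCCC(=O)N(C)OC | intermediate
10 | 8-[(tert-butyldiphenylsilyl)oxy]-N-methoxy-N-methyloctanamide | CON(C)C(=O)CCCCCCCO[Si](c1ccccc1)(c1ccccc1)C(C)(C)C | intermediate
11 | (E)-2-methyl-3-[(2S)-2-methyloxetan-2-yl]prop-1-en-1-yllithium | C[C@@]1(C/C(C)=C/[Li])OCC1 | intermediate
12 | (2E)-11-[(tert-butyldiphenylsilyl)oxy]-2-methyl-1-[(2S)-2-methyloxetan-2-yl]undec-2-en-4-one | C[C@@]1(C/C(C)=C/C(=O)CCCCCCCO[Si](c2ccccc2)(c2ccccc2)C(C)(C)C)OCC1 | intermediate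
13 | (2E,4R)-11-[(tert-butyldiphenylsilyl)oxy]-2-methyl-1-[(2S)-2-methyloxetan-2-yl]undec-2-en-4-ol | C[C@@]1(C/C(C)=C/[C@H](O)CCCCCCCO[Si](c2ccccc2)(c2ccccc2)C(C)(C)C)OCC1 | intermediate
14 | (2E,4R)-11-[(tert-butyldiphenylsilyl)oxy]-2-methyl-1-[(2S)-2-methyloxetan-2-yl]undec-2-en-4-yl acetate | C[C@@]1(C/C(C)=C/[C@H](OC(C)=O)CCCCCCCO[Si](c2ccccc2)(c2ccccc2)C(C)(C)C)OCC1 | intermediate
15 | (3R,5E,7R)-14-[(tert-butyldiphenylsilyl)oxy]-3-hydroperoxy-1-hydroxy-3,5-dimethyltetradec-5-en-7-yl acetate | OCC[C@](C)(OO)C/C(C)=C/[C@H](OC(C)=O)CCCCCCCO[Si](c1ccccc1)(c1ccccc1)C(C)(C)C | intermediate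
16 | (3R,5E,7R)-1-[(tert-butyldimethylsilyl)oxy]-3-[(tert-butyldimethylsilyl)peroxy]-14-[(tert-butyldiphenylsilyl)oxy]-3,5-dimethyltetradec-5-en-7-yl acetate | CC(C)(C)[Si](C)(C)OCC[C@](C)(OO[Si](C)(C)C(C)(C)C)C/C(C)=C/[C@H](OC(C)=O)CCCCCCCO[Si](c1ccccc1)(c1ccccc1)C(C)(C)C | intermediate
17 | (3R,5E,7R)-1-[(tert-butyldimethylsilyl)oxy]-14-[(tert-butyldiphenylsilyl)oxy]-3-hydroperoxy-3,5-dimethyltetradec-5-en-7-ol (key-step precursor) | CC(C)(C)[Si](C)(C)OCC[C@](C)(OO)C/C(C)=C/[C@H](O)CCCCCCCO[Si](c1ccccc1)(c1ccccc1)C(C)(C)C | intermediate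
18 | (3S,5S)-3-{2-[(tert-butyldimethylsilyl)oxy]ethyl}-5-{(1E)-9-[(tert-butyldiphenylsilyl)oxy]non-1-en-1-yl}-3,5-dimethyl-1,2-dioxolane (key-step product) | CC(C)(C)[Si](c1ccccc1)(c1ccccc1)OCCCCCCC/C=C/[C@]2(C)C[C@](C)(CCO[Si](C)(C)C(C)(C)C)OO2 | intermediate
19 | (3S,5R)-3-{2-[(tert-butyldimethylsilyl)oxy]ethyl}-5-{9-[(tert-butyldiphenylsilyl)oxy]nonyl}-3,5-dimethyl-1,2-dioxolane | CC(C)(C)[Si](c1ccccc1)(c1ccccc1)OCCCCCCCCC[C@]2(C)C[C@](C)(CCO[Si](C)(C)C(C)(C)C)OO2 | intermediate
20 | 2-[(3S,5R)-5-{9-[(tert-butyldiphenylsilyl)oxy]nonyl}-3,5-dimethyl-1,2-dioxolan-3-yl]ethanol | CC(C)(C)[Si](c1ccccc1)(c1ccccc1)OCCCCCCCCC[C@]2(C)C[C@](C)(CCO)OO2 | intermediate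
21 | 2-[(3R,5R)-5-{9-[(tert-butyldiphenylsilyl)oxy]nonyl}-3,5-dimethyl-1,2-dioxolan-3-yl]acetic acid | CC(C)(C)[Si](c1ccccc1)(c1ccccc1)OCCCCCCCCC[C@]2(C)C[C@](C)(CC(=O)O)OO2 | intermediate
22 | 2-[(3R,5R)-5-(9-hydroxynonyl)-3,5-dimethyl-1,2-dioxolan-3-yl]acetic acid | OCCCCCCCCC[C@]1(C)C[C@](C)(CC(=O)O)OO1 | intermediate
23 | 2-[(3R,5R)-3,5-dimethyl-5-(9-oxononyl)-1,2-dioxolan-3-yl]acetic acid | O=CCCCCCCCC[C@]1(C)C[C@](C)(CC(=O)O)OO1 | intermediate
24 | (2E,4E)-hepta-2,4-dienal | CC/C=C/C=C/C=O | starting material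
25 | (2E,4E)-hepta-2,4-dien-1-ol | CC/C=C/C=C/CO | intermediate
26 | (2E,4E)-1-bromohepta-2,4-diene | CC/C=C/C=C/CBr | intermediate
27 | diethyl [(2E,4E)-hepta-2,4-dien-1-yl]phosphonate | CC/C=C/C=C/CP(=O)(OCC)OCC | intermediate
28 | diethyl [(2E,4E)-1-lithiohepta-2,4-dien-1-yl]phosphonate | CC/C=C/C=C/C([Li])P(=O)(OCC)OCC | intermediate
29 | 2-[(3R,5R)-5-[(9E,11E,13E)-hexadeca-9,11,13-trien-1-yl]-3,5-dimethyl-1,2-dioxolan-3-yl]acetic acid | CC/C=C/C=C/C=C/CCCCCCCC[C@]1(C)C[C@](C)(CC(=O)O)OO1 | target

## Step count and risk assessment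

Total step count: 21.
Longest linear sequence: 16 steps from 1 (steps 1, 2, 3, 6–17, 21).

### Steps most likely to fail

1. **Step 12 (Proposed new method).**
   - What may go wrong:
     - Pd(II)-induced O–O cleavage or Hock-type fragmentation of the hydroperoxide.
     - β-Hydride elimination in place of β-hydroxide elimination.
     - Acid-induced ionisation of the allylic alcohol, or of the tertiary allylic peroxide once formed, which would erode the chirality transfer.
   - Fallback, all known chemistry, sets out from 12 and comes back at 20. The oxetane of 12 is perhydrolysed with inversion (ethereal H2O2, TMSOTf) to (3R,5E)-14-[(tert-butyldiphenylsilyl)oxy]-3-hydroperoxy-1-hydroxy-3,5-dimethyltetradec-5-en-7-one F1. Et2NH in CF3CH2OH then brings about the intramolecular conjugate (peroxy-Michael) addition, 5-exo-trig, to the β-peroxy ketone 9-[(tert-butyldiphenylsilyl)oxy]-1-[(3S,5S)-5-(2-hydroxyethyl)-3,5-dimethyl-1,2-dioxolan-3-yl]nonan-2-one F2. Its C5 epimers are controlled only by C3 and are separated by chromatography. Condensation with TsNHNH2 gives the tosylhydrazone F3. Reduction with catecholborane followed by NaOAc·3H2O (hydrazone deoxygenation) removes the C2′ oxygen and gives 20.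

2. **Step 9.**
   - What may go wrong:
     - Ionisation of the allylic acetate by the Lewis acid, with allylic peroxidation or transposition.
     - Leakage of the opening into a free C3 cation, helped by the C5=C1′ π-bond, with erosion of the inversion.
     - Oligomerisation by attack of product hydroxyls on activated oxetane.
   - Fallback sets out from 12 and comes back at 17. The perhydrolysis is moved to the enone stage, where the carbonyl group deactivates the alkene and no ionisable allylic ester is present. Compound 12 gives the hydroperoxy enone F1 of the first fallback, which is silylated at once (TBSCl, imidazole) to (3R,5E)-1-[(tert-butyldimethylsilyl)oxy]-3-[(tert-butyldimethylsilyl)peroxy]-14-[(tert-butyldiphenylsilyl)oxy]-3,5-dimethyltetradec-5-en-7-one F4. CBS reduction ((S)-Me-CBS, catecholborane, −78 °C) gives (3R,5E,7R)-1-[(tert-butyldimethylsilyl)oxy]-3-[(tert-butyldimethylsilyl)peroxy]-14-[(tert-butyldiphenylsilyl)oxy]-3,5-dimethyltetradec-5-en-7-ol F5. K2CO3/MeOH then cleaves only the silyl peroxide and gives 17.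

3. **Step 21.**
   - What may go wrong:
     - Incomplete E-selectivity at C9′=C10′.
     - Attack of the carbanion on the O–O bond.
     - Base-induced β-elimination across C2–C3.
     - Sluggish reaction of the lithium carboxylate.
   - Fallback sets out from 22 and comes back at 29. The polarity of the olefination is reversed so that commercial dienal 24 is the electrophile. TMSCHN2 gives methyl 2-[(3R,5R)-5-(9-hydroxynonyl)-3,5-dimethyl-1,2-dioxolan-3-yl]acetate F6, and MsCl/Et3N gives the mesylate F7. 1-Phenyl-1H-tetrazole-5-thiol with K2CO3 in acetone gives the tetrazolyl sulfide F8, and (NH4)6Mo7O24/H2O2 in EtOH gives the tetrazolyl sulfone F9. Julia–Kocienski olefination (KHMDS, DME, −60 °C, then 24) gives the triene methyl ester F10. LiOH in THF/H2O gives 29.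

## Further compounds

F1 | step 12 | (3R,5E)-14-[(tert-butyldiphenylsilyl)oxy]-3-hydroperoxy-1-hydroxy-3,5-dimethyltetradec-5-en-7-one | OCC[C@](C)(OO)C/C(C)=C/C(=O)CCCCCCCO[Si](c1ccccc1)(c1ccccc1)C(C)(C)C
F2 | step 12 | 9-[(tert-butyldiphenylsilyl)oxy]-1-[(3S,5S)-5-(2-hydroxyethyl)-3,5-dimethyl-1,2-dioxolan-3-yl]nonan-2-one | CC(C)(C)[Si](c1ccccc1)(c1ccccc1)OCCCCCCCC(=O)C[C@]2(C)C[C@](C)(CCO)OO2
F3 | step 12 | 4-methylbenzenesulfonohydrazone (tosylhydrazone) of F2 | CC(C)(C)[Si](c1ccccc1)(c1ccccc1)OCCCCCCCC(=NNS(=O)(=O)c1ccc(C)cc1)C[C@]2(C)C[C@](C)(CCO)OO2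
F4 | step 9 | (3R,5E)-1-[(tert-butyldimethylsilyl)oxy]-3-[(tert-butyldimethylsilyl)peroxy]-14-[(tert-butyldiphenylsilyl)oxy]-3,5-dimethyltetradec-5-en-7-one | CC(C)(C)[Si](C)(C)OCC[C@](C)(OO[Si](C)(C)C(C)(C)C)C/C(C)=C/C(=O)CCCCCCCO[Si](c1ccccc1)(c1ccccc1)C(C)(C)C
F5 | step 9 | (3R,5E,7R)-1-[(tert-butyldimethylsilyl)oxy]-3-[(tert-butyldimethylsilyl)peroxy]-14-[(tert-butyldiphenylsilyl)oxy]-3,5-dimethyltetradec-5-en-7-ol | CC(C)(C)[Si](C)(C)OCC[C@](C)(OO[Si](C)(C)C(C)(C)C)C/C(C)=C/[C@H](O)CCCCCCCO[Si](c1ccccc1)(c1ccccc1)C(C)(C)C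
F6 | step 21 | methyl 2-[(3R,5R)-5-(9-hydroxynonyl)-3,5-dimethyl-1,2-dioxolan-3-yl]acetate | OCCCCCCCCC[C@]1(C)C[C@](C)(CC(=O)OC)OO1
F7 | step 21 | methyl 2-[(3R,5R)-3,5-dimethyl-5-{9-[(methylsulfonyl)oxy]nonyl}-1,2-dioxolan-3-yl]acetate | CS(=O)(=O)OCCCCCCCCC[C@]1(C)C[C@](C)(CC(=O)OC)OO1
F8 | step 21 | methyl 2-[(3R,5R)-3,5-dimethyl-5-{9-[(1-phenyl-1H-tetrazol-5-yl)sulfanyl]nonyl}-1,2-dioxolan-3-yl]acetate | c1ccccc1n1nnnc1SCCCCCCCCC[C@]2(C)C[C@](C)(CC(=O)OC)OO2
F9 | step 21 | methyl 2-[(3R,5R)-3,5-dimethyl-5-{9-[(1-phenyl-1H-tetrazol-5-yl)sulfonyl]nonyl}-1,2-dioxolan-3-yl]acetate | c1ccccc1n1nnnc1S(=O)(=O)CCCCCCCCC[C@]2(C)C[C@](C)(CC(=O)OC)OO2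
F10 | step 21 | methyl 2-[(3R,5R)-5-[(9E,11E,13E)-hexadeca-9,11,13-trien-1-yl]-3,5-dimethyl-1,2-dioxolan-3-yl]acetate | CC/C=C/C=C/C=C/CCCCCCCC[C@]1(C)C[C@](C)(CC(=O)OC)OO1
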